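**Retrosynthetic overview**

1. Target ⇐ C8-selective isovaleroylation of an 8,9-cis-diol ⇐ OsO4 dihydroxylation anti to the C7 angelate ⇐ CBS-set C7 carbinol of a longipin-8-en-7-one.
2. Seven-membered ring (C5–C10 bond, formed last) ⇐ new titanocene-catalysed reductive coupling of a side-chain epoxide with a cyclobutanone tosylhydrazone (N2 lost, H left on C5).
3. Cyclobutane and six-membered ring (formed together, first) ⇐ crossed intramolecular vinylketene–alkene [2+2] of a C15 5-silyloxyfarnesoic acid, steered by its single stereocentre.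
4. C15 chain and first stereocentre ⇐ disulfonimide-catalysed asymmetric vinylogous Mukaiyama aldol of geranial with the silyl dienolate of methyl 3-methylbut-2-enoate.
5. Ring order: bicyclo[3.1.1]heptanone (four- and six-membered rings) → seven-membered ring → oxygenation of C7, C8, C9 and the two esters.

Assumption: the (S)-catalysts named in steps 2 and 11 are taken to give the configurations drawn; if a test run shows the opposite sense, the mirror-image catalyst is used.

Locants in names of tricyclic compounds (longipinane numbering): C1 (ketone carbon of the target), C2, C3 (secondary methyl), C4, C5, C6 (quaternary methyl), C7, C8, C9, C10 (gem-dimethyl), C11. The cyclobutane is C4–C5–C11–C6, with bonds C5–C10 and C6–C7.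

**Route**

Step 1
Reactants: 1 methyl 3-methylbut-2-enoate
Product: 2 tert-butyl[(1-methoxy-3-methylbuta-1,3-dien-1-yl)oxy]dimethylsilane (1Z drawn; ketene acetal geometry of no consequence)
Conditions: LiN(iPr)2, THF, −78 °C; TBSCl, DMPU, −78 °C → rt; distil
Reagents that add atoms: tert-butyldimethylsilyl chloride, CC(C)(C)[Si](C)(C)Cl
Why: Kinetic γ-deprotonation of the enoate and O-silylation of the extended lithium dienolate (silyl ketene acetal formation) give the 2-silyloxydiene needed for Mukaiyama chemistry.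

Step 2
Reactants: 2 tert-butyl[(1-methoxy-3-methylbuta-1,3-dien-1-yl)oxy]dimethylsilane; 3 geranial [(2E)-3,7-dimethylocta-2,6-dienal]
Product: 4 methyl (2E,5S,6E)-5-[(tert-butyldimethylsilyl)oxy]-3,7,11-trimethyldodeca-2,6,10-trienoate
Conditions: (S)-3,3′-bis[3,5-bis(trifluoromethyl)phenyl]-1,1′-binaphthyl-2,2′-disulfonimide (2 mol %), Et2O, −78 °C; pyridine quench
Reagents that add atoms: none
Why: Catalytic asymmetric vinylogous Mukaiyama aldol reaction in which the N-silylated chiral disulfonimide (a silylium ion paired with the chiral anion) activates the enal for 1,2-attack by the dienolate γ-carbon on the aldehyde Si face, setting the first stereocentre (5S) and passing the TBS group to the new oxygen so that the aldol is isolated as its silyl ether.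

Step 3
Reactants: 4 methyl (2E,5S,6E)-5-[(tert-butyldimethylsilyl)oxy]-3,7,11-trimethyldodeca-2,6,10-trienoate
Product: 5 (2E,5S,6E)-5-[(tert-butyldimethylsilyl)oxy]-3,7,11-trimethyldodeca-2,6,10-trienoic acid
Conditions: LiOH·H2O, THF/MeOH/H2O, 40 °C; then 1 M HCl to pH 4, 0 °C
Reagents that add atoms: lithium hydroxide, [Li+].[OH-]
Why: Saponification of the conjugated methyl ester leaves the secondary allylic TBS ether intact under LiOH and brief cold acidification.

Step 4
Reactants: 5 (2E,5S,6E)-5-[(tert-butyldimethylsilyl)oxy]-3,7,11-trimethyldodeca-2,6,10-trienoic acid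
Product: 8 4-[(tert-butyldimethylsilyl)oxy]-7-methyl-7-(4-methylpent-3-en-1-yl)-2-methylidenebicyclo[3.1.1]heptan-6-one (4-OTBS trans to the C7 bridge; 7-methyl syn to the C2–C4 bridge), via acid chloride 6 (not isolated), via vinylketene 7 (not isolated)
Conditions: 1-chloro-N,N,2-trimethylprop-1-en-1-amine, CH2Cl2, 0 °C → rt; then syringe-pump addition to Et3N, PhMe, 110 °C (0.005 M)
Reagents that add atoms: none
Why: Crossed intramolecular vinylketene–alkene [2+2] cycloaddition (the mode known for geranoyl and farnesoyl chlorides) in which the ketene carbonyl carbon bonds to the less substituted alkene carbon and the α-carbon to the methyl-bearing one, the E-alkene placing the C7 methyl syn to the three-carbon bridge while allylic 1,3-strain between that methyl and the silyloxy group fixes the alkene face, so the one stereocentre of 5 sets all three ring stereocentres.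

Step 5
Reactants: 8 4-[(tert-butyldimethylsilyl)oxy]-7-methyl-7-(4-methylpent-3-en-1-yl)-2-methylidenebicyclo[3.1.1]heptan-6-one
Product: 9 4-[(tert-butyldimethylsilyl)oxy]-7-[2-(3,3-dimethyloxiran-2-yl)ethyl]-7-methyl-2-methylidenebicyclo[3.1.1]heptan-6-one (both epoxide epimers)
Conditions: dimethyldioxirane (1.05 equiv), acetone, −20 °C
Reagents that add atoms: dimethyldioxirane, CC1(C)OO1
Why: Dioxirane epoxidation is fastest at the trisubstituted side-chain alkene and, unlike a peracid, cannot cause Baeyer–Villiger oxidation of the cyclobutanone; both epimers are carried on because this centre is removed in step 9.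

Step 6
Reactants: 9 4-[(tert-butyldimethylsilyl)oxy]-7-[2-(3,3-dimethyloxiran-2-yl)ethyl]-7-methyl-2-methylidenebicyclo[3.1.1]heptan-6-one
Product: 10 N′-tosylhydrazone of 9 at C6
Conditions: TsNHNH2, EtOH, 40 °C
Reagents that add atoms: 4-methylbenzenesulfonohydrazide, Cc1ccc(cc1)S(=O)(=O)NN
Why: Hydrazone formation on the strained, non-enolisable cyclobutanone needs no acid, so the epoxide survives.

Step 7
Reactants: 10 N′-tosylhydrazone of 9 at C6
Product: 13 1-[(tert-butyldimethylsilyl)oxy]-3-methylidenelongipinan-9-ol (C9 epimers), via cyclised tosylhydrazide 11 (not isolated), via diazene 12 (not isolated)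
Conditions: Cp2TiCl2 (0.2 equiv), Zn dust, 2,4,6-collidine·HCl, THF (0.01 M), 25 °C; then 60 °C
Reagents that add atoms: none
Why: Proposed new method: trivalent titanium (Cp2TiCl made from Cp2TiCl2 and Zn) opens the epoxide homolytically to the tertiary C10 radical (Nugent–RajanBabu opening), which adds to the hydrazone carbon from the only face it can reach because the side chain sits cis-1,3 to that carbon across the cyclobutane, the hydrazinyl radical is reduced and protonated to hydrazide 11, and loss of sulfinate then of N2 from diazene 12 leaves hydrogen on C5 (Wolff–Kishner-type denitrogenation), so the C5–C10 bond and the seven-membered ring form with the ketone oxygen removed in the same flask; the closest known reactions are titanocene-mediated epoxide radical cyclisations onto carbonyl groups and iron-hydride alkene–tosylhydrazone reductive alkylations.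

Step 8
Reactants: 13 1-[(tert-butyldimethylsilyl)oxy]-3-methylidenelongipinan-9-ol
Product: 14 1-[(tert-butyldimethylsilyl)oxy]longipinan-9-ol (3-methyl syn to C6; C9 epimers)
Conditions: H2 (1 atm), PtO2, EtOAc, rt
Reagents that add atoms: none
Why: Heterogeneous hydrogenation adds to the exocyclic alkene from the C5 side, away from the methyl-bearing C6 bridge (as β-pinene gives cis-pinane), which sets C3 with its methyl syn to C6; the C1 silyl ether is pseudo-equatorial and trans to C6, so it should not shield that face.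

Step 9
Reactants: 14 1-[(tert-butyldimethylsilyl)oxy]longipinan-9-ol
Product: 15 1-[(tert-butyldimethylsilyl)oxy]longipin-8-ene
Conditions: Burgess reagent, PhMe, 70 °C
Reagents that add atoms: none
Why: Burgess dehydration (syn elimination of the sulfamate ester) can only take a C8 hydrogen because C10 is quaternary, so either C9 epimer gives the 8,9-alkene, as 4,4-dimethyl 3-ols of triterpenes give 2-enes with this reagent.

Step 10
Reactants: 15 1-[(tert-butyldimethylsilyl)oxy]longipin-8-ene
Product: 17 1-[(tert-butyldimethylsilyl)oxy]longipin-8-en-7-one, via allylic alcohol 16 (not isolated)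
Conditions: SeO2 (0.5 equiv), t-BuOOH, CH2Cl2, 35 °C; then Dess–Martin periodinane, CH2Cl2, rt
Reagents that add atoms: tert-butyl hydroperoxide, CC(C)(C)OO; selenium dioxide, O=[Se]=O (relays the oxygen)
Why: Selenium dioxide allylic oxidation (ene reaction then [2,3]-sigmatropic shift) can only oxygenate C7, the sole allylic C–H position, and returns the double bond to C8=C9, and Dess–Martin oxidation of the crude epimeric alcohols 16 converges on one enone.

Step 11
Reactants: 17 1-[(tert-butyldimethylsilyl)oxy]longipin-8-en-7-one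
Product: 18 (7R)-1-[(tert-butyldimethylsilyl)oxy]longipin-8-en-7-ol (7-OH on the C11 side)
Conditions: (S)-2-methyl-CBS-oxazaborolidine (0.2 equiv), catecholborane, PhMe, −78 °C; aqueous work-up
Reagents that add atoms: none
Why: Corey–Bakshi–Shibata reduction delivers hydride to one carbonyl face with the quaternary C6 arm as the large group, which is needed because the seven-membered ring is nearly mirror-symmetric and offers little substrate bias.

Step 12
Reactants: 18 (7R)-1-[(tert-butyldimethylsilyl)oxy]longipin-8-en-7-ol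
Product: 19 (7R)-1-[(tert-butyldimethylsilyl)oxy]longipin-8-en-7-yl (Z)-2-methylbut-2-enoate
Conditions: angelic acid, 2,4,6-trichlorobenzoyl chloride, Et3N, PhMe, rt; then 18, 80 °C
Reagents that add atoms: angelic acid [(Z)-2-methylbut-2-enoic acid], C/C=C(/C)C(=O)O
Why: Yamaguchi-type esterification with the preformed mixed anhydride and no nucleophilic catalyst acylates the hindered alcohol at the unhindered angeloyl carbonyl without angelate-to-tiglate isomerisation.

Step 13
Reactants: 19 (7R)-1-[(tert-butyldimethylsilyl)oxy]longipin-8-en-7-yl (Z)-2-methylbut-2-enoate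
Product: 20 (7R)-1-hydroxylongipin-8-en-7-yl (Z)-2-methylbut-2-enoate
Conditions: HF·pyridine, pyridine, THF, 0 °C → rt
Reagents that add atoms: none
Why: Buffered fluoride desilylation removes the TBS ether without touching the allylic angelate.

Step 14
Reactants: 20 (7R)-1-hydroxylongipin-8-en-7-yl (Z)-2-methylbut-2-enoate
Product: 21 (7R)-1-oxolongipin-8-en-7-yl (Z)-2-methylbut-2-enoate
Conditions: Dess–Martin periodinane, CH2Cl2, rt
Reagents that add atoms: none
Why: Dess–Martin oxidation of the only free alcohol gives the C1 ketone under neutral conditions.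

Step 15
Reactants: 21 (7R)-1-oxolongipin-8-en-7-yl (Z)-2-methylbut-2-enoate
Product: 22 8,9-dihydroxy-1-oxolongipinan-7-yl (Z)-2-methylbut-2-enoate (8,9-cis-diol on the C4 side; trans to the 7-ester)
Conditions: OsO4 (5 mol %), NMO, acetone/H2O 10:1, 0 °C
Reagents that add atoms: osmium tetroxide, O=[Os](=O)(=O)=O; N-methylmorpholine N-oxide, C[N+]1([O-])CCOCC1; water, O
Why: Upjohn dihydroxylation adds suprafacially to the ring alkene anti to the allylic C7 ester (Kishi's rule, reinforced by the ester blocking its own face), setting C8 and C9 cis to each other and trans to C7, while the electron-poor trisubstituted angelate alkene reacts much more slowly.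

Step 16
Reactants: 22 8,9-dihydroxy-1-oxolongipinan-7-yl (Z)-2-methylbut-2-enoate
Product: 23 CNP0323312.1 [9-hydroxy-8-(3-methylbutanoyloxy)-1-oxolongipinan-7-yl (Z)-2-methylbut-2-enoate]
Conditions: 3-methylbutanoic anhydride (1.1 equiv), pyridine, DMAP (5 mol %), CH2Cl2, −20 °C
Reagents that add atoms: 3-methylbutanoic anhydride, CC(C)CC(=O)OC(=O)CC(C)C
Why: Regioselective acylation of the diol takes the C8 hydroxyl because the C9 hydroxyl is neopentyl next to the gem-dimethyl carbon, giving the target.

**Compound list**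

1 | methyl 3-methylbut-2-enoate | COC(=O)C=C(C)C | starting material
2 | tert-butyl[(1-methoxy-3-methylbuta-1,3-dien-1-yl)oxy]dimethylsilane | C=C(C)/C=C(\O[Si](C)(C)C(C)(C)C)OC | intermediate
3 | geranial, (2E)-3,7-dimethylocta-2,6-dienal | CC(C)=CCC/C(C)=C/C=O | starting material
4 | methyl (2E,5S,6E)-5-[(tert-butyldimethylsilyl)oxy]-3,7,11-trimethyldodeca-2,6,10-trienoate | COC(=O)/C=C(\C)C[C@H](O[Si](C)(C)C(C)(C)C)/C=C(\C)CCC=C(C)C | intermediate
5 | (2E,5S,6E)-5-[(tert-butyldimethylsilyl)oxy]-3,7,11-trimethyldodeca-2,6,10-trienoic acid | OC(=O)/C=C(\C)C[C@H](O[Si](C)(C)C(C)(C)C)/C=C(\C)CCC=C(C)C | intermediate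
6 | acid chloride of 5 | ClC(=O)/C=C(\C)C[C@H](O[Si](C)(C)C(C)(C)C)/C=C(\C)CCC=C(C)C | intermediate (not isolated)
7 | (5S,6E)-5-[(tert-butyldimethylsilyl)oxy]-7,11-dimethyl-3-methylidenedodeca-1,6,10-trien-1-one (vinylketene) | O=C=CC(=C)C[C@H](O[Si](C)(C)C(C)(C)C)/C=C(\C)CCC=C(C)C | intermediate (not isolated)
8 | 4-[(tert-butyldimethylsilyl)oxy]-7-methyl-7-(4-methylpent-3-en-1-yl)-2-methylidenebicyclo[3.1.1]heptan-6-one; 4-OTBS trans to the C7 bridge, 7-methyl syn to the C2–C4 bridge | O=C1[C@@H]2C(=C)C[C@H](O[Si](C)(C)C(C)(C)C)[C@H]1[C@@]2(CCC=C(C)C)C | intermediate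
9 | side-chain epoxide of 8 (epoxide epimers) | O=C1[C@@H]2C(=C)C[C@H](O[Si](C)(C)C(C)(C)C)[C@H]1[C@@]2(CCC3OC3(C)C)C | intermediate
10 | C6 N′-tosylhydrazone of 9 | Cc1ccc(cc1)S(=O)(=O)NN=C1[C@@H]2C(=C)C[C@H](O[Si](C)(C)C(C)(C)C)[C@H]1[C@@]2(CCC3OC3(C)C)C | intermediate
11 | 1-[(tert-butyldimethylsilyl)oxy]-3-methylidene-5-(2-tosylhydrazinyl)longipinan-9-ol | C1CC(O)C(C)(C)[C@@]2(NNS(=O)(=O)c4ccc(C)cc4)[C@@H]3C(=C)C[C@H](O[Si](C)(C)C(C)(C)C)[C@H]2[C@@]31C | intermediate (not isolated)
12 | 1-[(tert-butyldimethylsilyl)oxy]-5-diazenyl-3-methylidenelongipinan-9-ol | C1CC(O)C(C)(C)[C@@]2(N=N)[C@@H]3C(=C)C[C@H](O[Si](C)(C)C(C)(C)C)[C@H]2[C@@]31C | intermediate (not isolated)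
13 | 1-[(tert-butyldimethylsilyl)oxy]-3-methylidenelongipinan-9-ol (C9 epimers; 1-OTBS trans to C6) | C1CC(O)C(C)(C)[C@H]2[C@@H]3C(=C)C[C@H](O[Si](C)(C)C(C)(C)C)[C@H]2[C@@]31C | intermediate
14 | 1-[(tert-butyldimethylsilyl)oxy]longipinan-9-ol (3-methyl syn to C6; C9 epimers) | C1CC(O)C(C)(C)[C@H]2[C@@H]3[C@@H](C)C[C@H](O[Si](C)(C)C(C)(C)C)[C@H]2[C@@]31C | intermediate
15 | 1-[(tert-butyldimethylsilyl)oxy]longipin-8-ene | C1C=CC(C)(C)[C@H]2[C@@H]3[C@@H](C)C[C@H](O[Si](C)(C)C(C)(C)C)[C@H]2[C@@]31C | intermediate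
16 | 1-[(tert-butyldimethylsilyl)oxy]longipin-8-en-7-ol (C7 epimers) | OC1C=CC(C)(C)[C@H]2[C@@H]3[C@@H](C)C[C@H](O[Si](C)(C)C(C)(C)C)[C@H]2[C@@]31C | intermediate (not isolated)
17 | 1-[(tert-butyldimethylsilyl)oxy]longipin-8-en-7-one | O=C1C=CC(C)(C)[C@H]2[C@@H]3[C@@H](C)C[C@H](O[Si](C)(C)C(C)(C)C)[C@H]2[C@@]31C | intermediate
18 | (7R)-1-[(tert-butyldimethylsilyl)oxy]longipin-8-en-7-ol (7-OH on the C11 side) | O[C@@H]1C=CC(C)(C)[C@H]2[C@@H]3[C@@H](C)C[C@H](O[Si](C)(C)C(C)(C)C)[C@H]2[C@@]31C | intermediate
19 | (7R)-1-[(tert-butyldimethylsilyl)oxy]longipin-8-en-7-yl (Z)-2-methylbut-2-enoate | C/C=C(/C)C(=O)O[C@@H]1C=CC(C)(C)[C@H]2[C@@H]3[C@@H](C)C[C@H](O[Si](C)(C)C(C)(C)C)[C@H]2[C@@]31C | intermediate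
20 | (7R)-1-hydroxylongipin-8-en-7-yl (Z)-2-methylbut-2-enoate | C/C=C(/C)C(=O)O[C@@H]1C=CC(C)(C)[C@H]2[C@@H]3[C@@H](C)C[C@H](O)[C@H]2[C@@]31C | intermediate
21 | (7R)-1-oxolongipin-8-en-7-yl (Z)-2-methylbut-2-enoate | C/C=C(/C)C(=O)O[C@@H]1C=CC(C)(C)[C@H]2[C@@H]3[C@@H](C)CC(=O)[C@H]2[C@@]31C | intermediate
22 | 8,9-dihydroxy-1-oxolongipinan-7-yl (Z)-2-methylbut-2-enoate (8-OH and 9-OH cis, on the C4 side; 7-ester on the C11 side) | C/C=C(/C)C(=O)O[C@@H]1[C@@H](O)[C@@H](O)C(C)(C)[C@H]2[C@@H]3[C@@H](C)CC(=O)[C@H]2[C@@]31C | intermediate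
23 | CNP0323312.1, 9-hydroxy-8-(3-methylbutanoyloxy)-1-oxolongipinan-7-yl (Z)-2-methylbut-2-enoate | C/C=C(/C)C(=O)O[C@@H]1[C@@H](OC(=O)CC(C)C)[C@@H](O)C(C)(C)[C@H]2[C@@H]3[C@@H](C)CC(=O)[C@H]2[C@@]31C | target

**Step count and risks**

Total steps: 16. Longest linear sequence: 16 steps (1 → 23); geranial 3 enters at step 2.

The three steps most likely to fail:

Step 7 (the new epoxide–hydrazone coupling). The tertiary radical may be quenched before it reaches the hindered C=N, or the hydrazide may not lose sulfinate cleanly. The fallback closes the ring with the known iron-hydride alkene–tosylhydrazone reductive alkylation. It sets out from 9: the exocyclic alkene is hydrogenated first (H2, PtO2) to the saturated epoxy ketone F1. The epoxide is then isomerised with diethylaluminium 2,2,6,6-tetramethylpiperidide (PhMe, −20 °C; the cyclobutanone cannot enolise) to the isopropenyl carbinol F2. TsNHNH2 gives the tosylhydrazone F3. Fe(acac)3 and PhSiH3 in EtOH at 60 °C then transfer a hydrogen atom to the isopropenyl CH2, the tertiary radical adds to the C=N, and sulfinate and N2 are lost, which gives 14, where the route is rejoined.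

Step 10 (allylic oxidation of a cis-alkene that is neopentyl on both sides). The ene step may be too slow, or the silyl ether may suffer. The fallback brings the C7 oxygen in by carbonyl transposition and also avoids the dehydration of step 9. It sets out from 14: Dess–Martin oxidation gives the C9 ketone F4. IBX (DMSO, 70 °C) dehydrogenates it to the 7-en-9-one F5, since only C8 can enolise. NaOH/H2O2 gives the 7,8-epoxy ketone F6. Wharton transposition (N2H4·H2O, AcOH) then gives the allylic alcohols 16, which the second stage of step 10 oxidises to 17.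

Step 11 (face selectivity at C7). The ring offers almost no substrate bias, and the alkenyl arm rather than the quaternary arm may act as the large group; in that case the (R)-catalyst is tried first. If catalyst control stays poor, the fallback sets out from 17: NaBH4 with CeCl3·7H2O in MeOH at −78 °C gives 18 together with its (7S)-epimer F7. The two are separated by chromatography, and F7 is returned to 17 with Dess–Martin periodinane and recycled, so the route is rejoined at 18.

Further compounds
F1 | step 7 | 4-[(tert-butyldimethylsilyl)oxy]-7-[2-(3,3-dimethyloxiran-2-yl)ethyl]-2,7-dimethylbicyclo[3.1.1]heptan-6-one (2-methyl syn to C7) | O=C1[C@@H]2[C@@H](C)C[C@H](O[Si](C)(C)C(C)(C)C)[C@H]1[C@@]2(CCC3OC3(C)C)C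
F2 | step 7 | 4-[(tert-butyldimethylsilyl)oxy]-7-(3-hydroxy-4-methylpent-4-en-1-yl)-2,7-dimethylbicyclo[3.1.1]heptan-6-one | O=C1[C@@H]2[C@@H](C)C[C@H](O[Si](C)(C)C(C)(C)C)[C@H]1[C@@]2(CCC(O)C(C)=C)C
F3 | step 7 | C6 N′-tosylhydrazone of F2 | Cc1ccc(cc1)S(=O)(=O)NN=C1[C@@H]2[C@@H](C)C[C@H](O[Si](C)(C)C(C)(C)C)[C@H]1[C@@]2(CCC(O)C(C)=C)C
F4 | step 10 | 1-[(tert-butyldimethylsilyl)oxy]longipinan-9-one | C1CC(=O)C(C)(C)[C@H]2[C@@H]3[C@@H](C)C[C@H](O[Si](C)(C)C(C)(C)C)[C@H]2[C@@]31C
F5 | step 10 | 1-[(tert-butyldimethylsilyl)oxy]longipin-7-en-9-one | C1=CC(=O)C(C)(C)[C@H]2[C@@H]3[C@@H](C)C[C@H](O[Si](C)(C)C(C)(C)C)[C@H]2[C@@]31C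
F6 | step 10 | 1-[(tert-butyldimethylsilyl)oxy]-7,8-epoxylongipinan-9-one | C14OC4C(=O)C(C)(C)[C@H]2[C@@H]3[C@@H](C)C[C@H](O[Si](C)(C)C(C)(C)C)[C@H]2[C@@]31C
F7 | step 11 | (7S)-1-[(tert-butyldimethylsilyl)oxy]longipin-8-en-7-ol | O[C@H]1C=CC(C)(C)[C@H]2[C@@H]3[C@@H](C)C[C@H](O[Si](C)(C)C(C)(C)C)[C@H]2[C@@]31C
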